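All runs are simulated from invented constants, and the scatter is random.

Target, the peak I want, stands at 20.7% of the substrate charged after 3.00 min in the north flask, and I book the rest of that substrate against it.

- north: substrate 0.35 M; partner 0.80 equiv; the very flask that is asked about, followed so far
- flask: substrate 0.35 M; partner 0.800 equiv; time 8.0 min

- north (time / min: intermediate C / %, target / %): 0.167: 2.6, 0; 0.500: 9.8, 2.1; 0.833: 12.5, 5.0; 1.33: 17.0, 7.6; 2.00: 16.8, 14.6; 2.50: 15.5, 15.7; 3.00: 12.0, 20.7

(readings scatter by 1 percentage point)

1. amount of intermediate C in percent of the substrate charged, at 50 s, 3.0 min and 8.0 min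

- the numbers in the tables scatter by 1 percentage point (one standard deviation)

My substrate ledger for the north flask at 3.00 min, in percent of the substrate charged, reads:

  target: 20.7%
  intermediate C: 12.0%
  not booked in these two columns: 67.3%

The entry that moves next is intermediate C, so I need the rate at which it passes into target. From 1.33 min to 3.00 min, target gains 13 percentage points while the four readings of c(intermediate C) average 15.3%. So

  gain / (time × mean) = 0.512 min⁻¹

This is the drain constant, a first-order rate constant: the target gained per minute for each percent of intermediate C present. It is a reading and carries the scatter of 1 point on each point.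

For the first two asked times, the readings themselves give me 12.5% and 12.0%. For 8.0 min, I let the 3.00 min reading drain with nothing feeding it:

  c(intermediate C) = 12.0% × exp(−0.512 min⁻¹ × 5.00 min) = 0.928%

Any feed lifts that figure. The forecast gives 13%, 12.3% and 1.7%, the last higher than my figure, and it warns: “this is uncertain if slow formation persists”.

The north flask gives 13.9%, 12.6% and 2.41%, so the forecast stands within its margin.

    substrate ⇌ intermediate A (K = 0.990, k = 0.200 s⁻¹)
    intermediate B ⇌ intermediate C (K = 2.20, k = 0.0450 s⁻¹)
    intermediate C → target (k = 0.00890 s⁻¹)
    substrate + partner → intermediate B (k = 0.0890 M⁻¹ s⁻¹)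
    substrate → side product (k = 0.0250 s⁻¹)

At 8.0 min, the north flask makes intermediate C at 0.347 of the rate at which it uses it up, each step taken net, which is less than the rate of use. From 4.00 min to 8.00 min, c(intermediate C) in this flask goes from 9.37% to 2.41%, an average fall of 0.340 min⁻¹, slower than the drain constant I read from the north run, 0.512 min⁻¹.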